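**Retrosynthetic overview**
- Ring A is bought as the aromatic ring of 2,4,6-trihydroxybenzophenone 1; its two C-prenyl bonds go back to prenyl bromide 2, giving the achiral diprenyl ketone 3.
- C7 comes from the chiral pool: (R)-lavandulol 4, activated as its triflate 5.
- Disconnection C5–C6: C-alkylative dearomatization of 3 by 5 gives the lavandulyl diprenyl trione 6.
- Disconnection C1–C8 (ring B, closed last): the tertiary C8 cation 7, formed from the isopropenyl group of 6, is trapped by the C1 enol carbon, the way the plant is thought to close this ring, giving 7-epi-clusianone 8.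
- Ring order: A (purchased), then B; both ring B bonds (C5–C6, then C1–C8) are made in one flask.

Assumption: 1 and (R)-(−)-lavandulol 4 (the natural enantiomer) are bought as such; the bicycle is numbered so that C8 carries the gem-dimethyl group, and CIP labels refer to the tautomers written in the SMILES.

**Route**

Step 1
Reactants: 1 2,4,6-trihydroxybenzophenone; 2 prenyl bromide (1-bromo-3-methylbut-2-ene)
Product: 3 2,4,6-trihydroxy-3,5-bis(3-methylbut-2-enyl)benzophenone (clusiaphenone B)
Conditions: 2 (2.1 equiv), 10% aq. KOH, 0 °C, 2 h
Reagents that add atoms: none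
Why: Twofold C-prenylation of the phloroglucinolate at its two equivalent free ring carbons (Friedel–Crafts-type C-alkylation of an ambident phenolate, favoured over O-alkylation in water); no stereocentre is formed.

Step 2
Reactants: 4 (R)-lavandulol
Product: 5 (R)-lavandulyl triflate
Conditions: Tf2O (1.1 equiv), 2,6-lutidine (1.3 equiv), CH2Cl2, −78 °C, 20 min; cold pentane/silica plug; used at once
Reagents that add atoms: trifluoromethanesulfonic anhydride, O=S(=O)(OS(=O)(=O)C(F)(F)F)C(F)(F)F
Why: O-sulfonylation (triflation) of the primary alcohol, in which no bond to C7 is touched, so the chiral-pool configuration is carried over unchanged.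

Step 3
Reactants: 3 clusiaphenone B; 5 (R)-lavandulyl triflate
Product: 8 7-epi-clusianone (target), via dearomatized lavandulyl trione 6 (not isolated), via tertiary C8 carbocation 7 (not isolated)
Conditions: 3, LiN(SiMe3)2 (3.0 equiv), THF, 0 °C; 5 (1.3 equiv), −20 to 0 °C, 2 h; HCO2H quench, evaporate; neat HCO2H (0.05 M), rt, 48–72 h; SiO2 chromatography
Reagents that add atoms: none
Why: Proposed new method: the lithium phenolate of 3 is C-alkylated at one of its two equivalent prenyl-bearing carbons by the primary triflate (SN2 alkylative dearomatization; closest known type: LiN(SiMe3)2-mediated dearomatization of acylphloroglucinols by alkyl triflates), which gives 6 as both C5 epimers because C7 is too remote to bias the new quaternary centre, and neat HCO2H then protonates the isopropenyl group to cation 7, whose capture by the C1 enol carbon (cation–olefin cyclization as in the biosynthesis; closest known type: formic acid-mediated closure of dearomatized lavandulyl acylphloroglucinols in the 7-exo series, where reversible O-cyclization feeds the irreversible C–C closure) is stereospecific: C7 is kept from 4, C1 must follow C5 because the new bond can only form on the face that carries the side chain, the (5R) epimer can close only through a boat-like transition state with the C7 prenyl outward and so gives the 7-endo target 8, and the (5S) epimer closes through the chair to the 7-exo diastereomer (clusianone series), which chromatography removes.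

**Compound list**

1 | 2,4,6-trihydroxybenzophenone | O=C(c1ccccc1)c1c(O)cc(O)cc1O | starting material
2 | prenyl bromide (1-bromo-3-methylbut-2-ene) | CC(C)=CCBr | starting material
3 | 2,4,6-trihydroxy-3,5-bis(3-methylbut-2-enyl)benzophenone (clusiaphenone B), achiral | CC(C)=CCc1c(O)c(CC=C(C)C)c(O)c(C(=O)c2ccccc2)c1O | intermediate
4 | (R)-(−)-lavandulol, (2R)-5-methyl-2-(prop-1-en-2-yl)hex-4-en-1-ol | CC(C)=CC[C@@H](CO)C(C)=C | starting material
5 | (R)-lavandulyl triflate, (2R)-5-methyl-2-(prop-1-en-2-yl)hex-4-enyl trifluoromethanesulfonate | CC(C)=CC[C@@H](COS(=O)(=O)C(F)(F)F)C(C)=C | intermediate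
6 | (6R)-2-benzoyl-3,5-dihydroxy-6-[(2S)-5-methyl-2-(prop-1-en-2-yl)hex-4-enyl]-4,6-bis(3-methylbut-2-enyl)cyclohexa-2,4-dien-1-one (one enol tautomer; the side-chain label reads S only because the CIP ranks change, the spatial arrangement is that of 4) | CC(C)=CC[C@@H](C[C@@]1(CC=C(C)C)C(=O)C(C(=O)c2ccccc2)=C(O)C(CC=C(C)C)=C1O)C(C)=C | intermediate
7 | tertiary carbocation formed from 6 by protonation of the CH2 of its isopropenyl group (2-propyl cation at C8) | CC(C)=CC[C@@H](C[C@@]1(CC=C(C)C)C(=O)C(C(=O)c2ccccc2)=C(O)C(CC=C(C)C)=C1O)[C+](C)C | intermediate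
8 | 7-epi-clusianone, (1S,5R,7S)-3-[hydroxy(phenyl)methylidene]-8,8-dimethyl-1,5,7-tris(3-methylbut-2-enyl)bicyclo[3.3.1]nonane-2,4,9-trione, C7 prenyl endo (on the side of the C2–C4 bridge) | CC(C)=CC[C@H]1C[C@@]2(CC=C(C)C)C(=O)/C(=C(/O)c3ccccc3)C(=O)[C@](CC=C(C)C)(C2=O)C1(C)C | target

**Step count and risks**

Total step count: 3. Longest linear sequence: 2 steps (1 → 3 → 8, or 4 → 5 → 8).

All three steps carry risk; in falling order:

Step 3. The hard triflate may O-alkylate instead of C-alkylate. The boat-like C–C closure is expected to be slower than the chair closure of the 7-exo series. This gives the ring prenyl groups time to interfere, by attack of the C5 prenyl olefin on cation 7 or by acid-induced chroman formation. At best half of 6 has the C5 configuration that leads to 8. The fallback replaces the two ring prenyl groups by allyl groups, which HCO2H does not protonate and which are poor cation traps, and converts them into prenyl groups at the end. It sets out from 1 and 5 and comes back to the route at 8. Compound 1 is C-allylated twice (allyl bromide, 10% aq. KOH, 0 °C) to 3,5-diallyl-2,4,6-trihydroxybenzophenone F1. F1 and 5 under the alkylation conditions of step 3 give the dearomatized diallyl lavandulyl trione F2. F2 can then be forced through the ring closure with longer times, gentle heating or a stronger acid, giving the 1,5-diallyl bicycle F3. Cross-metathesis of F3 with 2-methyl-2-butene (second-generation Grubbs catalyst RuCl2(PCy3)(H2IMes)(=CHPh), 40 °C) turns both allyl groups into prenyl groups and gives 8; the C7 prenyl group is degenerate under these conditions.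

Step 2. Triflate 5 is a β-branched homoallylic primary triflate and may ionize, rearrange or eliminate before it is used. The fallback gives up the sulfonate and inverts the order in which the two substituents reach C5. The unactivated lavandulyl electrophile then only has to attack an unhindered aromatic CH, and the quaternary centre is made with the far more reactive allylic bromide 2. It sets out from 4, 1 and 2 and comes back to the route at 6. Compound 4 is converted (I2, PPh3, imidazole, CH2Cl2, 0 °C) into (R)-lavandulyl iodide F4. Compound 1 is monoprenylated (2, 1.0 equiv, aq. KOH, 0 °C) to 2,4,6-trihydroxy-3-prenylbenzophenone F5. F5 is C-alkylated at its free ring carbon by F4 (NaOMe, MeOH, reflux) to the aromatic lavandulyl prenyl ketone F6. Dearomatizing prenylation of F6 with 2 (NaOMe, MeOH, 0 °C) gives 6 as both C5 epimers, beside the regioisomer prenylated at the other substituted carbon, which cannot close ring B. Compound 6 then enters the HCO2H stage of step 3.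

Step 1. Direct C-prenylation gives mixtures of mono-, di- and tri-C-prenylated and O-prenylated material, so the yield is modest. The fallback uses O-alkylation followed by rearrangement instead of direct C-alkylation. It sets out from 1 and 2 and comes back to the route at 3. Compounds 1 and 2 with K2CO3 in acetone give the bis(prenyl) ether 2-hydroxy-4,6-bis(3-methylbut-2-enyloxy)benzophenone F7, in which the chelated hydroxyl stays free. Bi(OTf)3 (cat.) in CH2Cl2 at rt then moves both prenyl groups from oxygen to the neighbouring free ring carbons ([1,3] shift of aryl prenyl ethers) and gives 3.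

**Further compounds**

F1 | step 3 | 3,5-diallyl-2,4,6-trihydroxybenzophenone | C=CCc1c(O)c(CC=C)c(O)c(C(=O)c2ccccc2)c1O
F2 | step 3 | (6R)-2-benzoyl-3,5-dihydroxy-6-[(2S)-5-methyl-2-(prop-1-en-2-yl)hex-4-enyl]-4,6-di(prop-2-enyl)cyclohexa-2,4-dien-1-one | CC(C)=CC[C@@H](C[C@@]1(CC=C)C(=O)C(C(=O)c2ccccc2)=C(O)C(CC=C)=C1O)C(C)=C
F3 | step 3 | (1S,5R,7S)-3-[hydroxy(phenyl)methylidene]-8,8-dimethyl-7-(3-methylbut-2-enyl)-1,5-di(prop-2-enyl)bicyclo[3.3.1]nonane-2,4,9-trione (C7 prenyl endo) | CC(C)=CC[C@H]1C[C@@]2(CC=C)C(=O)/C(=C(/O)c3ccccc3)C(=O)[C@](CC=C)(C2=O)C1(C)C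
F4 | step 2 | (R)-lavandulyl iodide, (2R)-1-iodo-5-methyl-2-(prop-1-en-2-yl)hex-4-ene | CC(C)=CC[C@@H](CI)C(C)=C
F5 | step 2 | 2,4,6-trihydroxy-3-(3-methylbut-2-enyl)benzophenone | CC(C)=CCc1c(O)cc(O)c(C(=O)c2ccccc2)c1O
F6 | step 2 | 2,4,6-trihydroxy-3-[(2S)-5-methyl-2-(prop-1-en-2-yl)hex-4-enyl]-5-(3-methylbut-2-enyl)benzophenone | CC(C)=CC[C@@H](Cc1c(O)c(CC=C(C)C)c(O)c(C(=O)c2ccccc2)c1O)C(C)=C
F7 | step 1 | 2-hydroxy-4,6-bis(3-methylbut-2-enyloxy)benzophenone | O=C(c1ccccc1)c1c(O)cc(OCC=C(C)C)cc1OCC=C(C)C
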